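**Retrosynthetic overview**
1. Feature used: in the furan ring, O1–C2=C3 plus the formyl carbon on C3 is the O–C=C–C(=O) chain of a β-keto ester enol. C3a and C7a are neighbouring ring A carbons that can enter the synthesis as C–I and C–Br.
2. The furan ring is the only ring formed, since rings A and B come with the starting materials. It is cut at C3–C3a and C7a–O1 into 1-bromo-2-iodo-3,5-dimethoxybenzene 2 and aroylacetate 6, which are joined in one flask by copper catalysis.
3. The C3 ester is taken to the formyl group (LiAlH4, MnO2) while all phenols are still masked. The formyl oxygen then steers BCl3 to the peri 4-OMe in the same operation that removes the 4'-benzyl group.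
4. The C5 prenyl group comes last: 4'-O-silylation, 4-O-(1,1-dimethylallyl) ether, aromatic Claisen shift to C5 (the only open ortho position of O4), desilylation.
5. Compound 2 comes from NIS iodination of 1-bromo-3,5-dimethoxybenzene. Compound 6 comes from benzylation and methoxycarbonylation of 4-hydroxy-2-methoxyacetophenone.

Key step: step 4

Assumption: the target is achiral, so no stereocontrol is needed, and the stereocentres of the transient compounds 7 and 17 are racemic and vanish; numbering is O1, C2, C3, C3a, C4–C7, C7a, ring A is the benzo ring and ring B the 2-aryl group (primed positions).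

Step 1
Reactants: 1 1-bromo-3,5-dimethoxybenzene
Product: 2 1-bromo-2-iodo-3,5-dimethoxybenzene
Conditions: NIS (1.05 equiv), MeCN, rt, dark
Reagents that add atoms: N-iodosuccinimide, O=C1CCC(=O)N1I
Why: Electrophilic aromatic iodination, in which both methoxy groups activate the two symmetry-equivalent positions next to bromine (ortho to one OMe, para to the other) more than the site between the two methoxy groups, so a single isomer with iodine beside bromine should form.

Step 2
Reactants: 3 1-(4-hydroxy-2-methoxyphenyl)ethanone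
Product: 4 1-[4-(benzyloxy)-2-methoxyphenyl]ethanone
Conditions: BnBr (1.1 equiv), K2CO3 (1.5 equiv), DMF, rt → 50 °C
Reagents that add atoms: benzyl bromide, BrCc1ccccc1
Why: Williamson ether synthesis on the only acidic OH, giving a benzyl ether that withstands NaH, hot K2CO3, hydride and MnO2 and later leaves together with the C4 methyl ether.

Step 3
Reactants: 4 1-[4-(benzyloxy)-2-methoxyphenyl]ethanone; 5 dimethyl carbonate
Product: 6 methyl 3-[4-(benzyloxy)-2-methoxyphenyl]-3-oxopropanoate
Conditions: NaH (2.5 equiv), 5 (5 equiv), THF, reflux; then 1 M HCl, 0 °C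
Reagents that add atoms: none
Why: Crossed Claisen condensation (C-methoxycarbonylation of the methyl ketone enolate), driven to completion by irreversible deprotonation of the β-keto ester as it forms.

Step 4
Reactants: 2 1-bromo-2-iodo-3,5-dimethoxybenzene; 6 methyl 3-[4-(benzyloxy)-2-methoxyphenyl]-3-oxopropanoate (1.3 equiv)
Product: 8 methyl 2-[4-(benzyloxy)-2-methoxyphenyl]-4,6-dimethoxybenzofuran-3-carboxylate, via alpha-aryl keto ester 7 (not isolated)
Conditions: CuI (20 mol %), K2CO3 (4 equiv), THF, 100 °C, sealed tube, Ar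
Reagents that add atoms: none
Why: K2CO3 converts 6 into its enolate, which also serves as the chelating ligand for CuI; this monovalent copper enolate inserts into the weaker C–I bond of 2, and reductive elimination from the trivalent copper aryl forms C3–C3a and gives 7 (Hurtley/Ullmann-type C-arylation of an activated methylene). Compound 7 is more acidic than 6 and enolises at once, which places its enolate oxygen beside the ortho C–Br bond, so a second copper cycle (intramolecular Ullmann O-arylation) forms C7a–O1. The furan ring closes in a five-membered exo-type mode, with the breaking C7a–Br bond outside the new ring, by C–O reductive elimination from a six-membered cupracycle, and aromatisation to the benzofuran makes the closure irreversible. The closest known reaction type is the CuI-catalysed domino C-/O-arylation of β-keto esters with 1-bromo-2-iodoarenes to 2,3-disubstituted benzofurans, used here on an aroylacetate and a more crowded iodide. No stereocentre results, because the α-carbon of 7 becomes sp2 C3. The step needs iodide to react before bromide and carbon before oxygen: the halogen pair in 2 secures the first and the soft copper-bound α-carbon of the enolate the second, so carbon ends beside the C4 methoxy group and oxygen at C7a, while the raised CuI loading answers the crowding of iodine by Br and OMe.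

Step 5
Reactants: 8 methyl 2-[4-(benzyloxy)-2-methoxyphenyl]-4,6-dimethoxybenzofuran-3-carboxylate
Product: 9 {2-[4-(benzyloxy)-2-methoxyphenyl]-4,6-dimethoxybenzofuran-3-yl}methanol
Conditions: LiAlH4 (1.5 equiv), THF, 0 °C → rt; then H2O
Reagents that add atoms: none
Why: Hydride reduction of the ester, placed here so that no free phenol, silyl ether or BCl3-labile methyl ester is involved, with the low temperature guarding the easily ionised C3 benzylic C–O bond against over-reduction.

Step 6
Reactants: 9 {2-[4-(benzyloxy)-2-methoxyphenyl]-4,6-dimethoxybenzofuran-3-yl}methanol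
Product: 10 2-[4-(benzyloxy)-2-methoxyphenyl]-4,6-dimethoxybenzofuran-3-carbaldehyde
Conditions: activated MnO2 (excess), CH2Cl2, rt
Reagents that add atoms: none
Why: Heterogeneous MnO2 oxidation of a benzylic-type heteroaryl carbinol, which is neutral, spares the acid-sensitive alcohol and stops at the aldehyde.

Step 7
Reactants: 10 2-[4-(benzyloxy)-2-methoxyphenyl]-4,6-dimethoxybenzofuran-3-carbaldehyde
Product: 11 4-hydroxy-2-(4-hydroxy-2-methoxyphenyl)-6-methoxybenzofuran-3-carbaldehyde
Conditions: BCl3 (1 M in CH2Cl2, 5 equiv), C6HMe5 (3 equiv), CH2Cl2, −78 → 0 °C; then H2O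
Reagents that add atoms: none
Why: Lewis acid ether cleavage, in which BCl3 with pentamethylbenzene as a non-basic benzyl cation trap removes the aryl benzyl ether at −78 °C, and on warming boron held on the strongly basic, vinylogous-ester-like formyl oxygen bridges to O4 so that chloride cuts this methyl group (chelation-controlled demethylation next to a carbonyl group), while the unchelated 6- and 2'-methyl ethers should stay inert to BCl3 at 0 °C.

Step 8
Reactants: 11 4-hydroxy-2-(4-hydroxy-2-methoxyphenyl)-6-methoxybenzofuran-3-carbaldehyde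
Product: 12 4-hydroxy-6-methoxy-2-{2-methoxy-4-[(triisopropylsilyl)oxy]phenyl}benzofuran-3-carbaldehyde
Conditions: i-Pr3SiCl (1.05 equiv), imidazole (1.2 equiv), DMF, 0 °C
Reagents that add atoms: chlorotriisopropylsilane, CC(C)[Si](Cl)(C(C)C)C(C)C
Why: Chemoselective silylation, since the 4'-OH is unhindered and the more acidic one (conjugated through C2=C3 with the formyl group) whereas the 4-OH is hydrogen-bonded to the formyl oxygen and shielded in the peri bay, so one equivalent of the bulky chlorosilane should react on ring B only.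

Step 9
Reactants: 13 2-methylbut-3-en-2-ol
Product: 15 tert-butyl 2-methylbut-3-en-2-yl carbonate, via lithium 2-methylbut-3-en-2-olate 14 (not isolated)
Conditions: n-BuLi (1.05 equiv), THF, −78 → 0 °C; then Boc2O (1.1 equiv), 0 °C → rt; then H2O
Reagents that add atoms: di-tert-butyl dicarbonate, CC(C)(C)OC(=O)OC(=O)OC(C)(C)C
Why: O-acylation of a tertiary lithium alkoxide with Boc2O, the standard access to tertiary allylic carbonates.

Step 10
Reactants: 12 4-hydroxy-6-methoxy-2-{2-methoxy-4-[(triisopropylsilyl)oxy]phenyl}benzofuran-3-carbaldehyde; 15 tert-butyl 2-methylbut-3-en-2-yl carbonate (3 equiv)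
Product: 16 6-methoxy-2-{2-methoxy-4-[(triisopropylsilyl)oxy]phenyl}-4-[(2-methylbut-3-en-2-yl)oxy]benzofuran-3-carbaldehyde
Conditions: Pd(PPh3)4 (10 mol %), THF, 0 °C → rt
Reagents that add atoms: none
Why: Tsuji–Trost O-allylation, in which zerovalent palladium ionises 15 with loss of CO2, the tert-butoxide set free deprotonates the chelated 4-OH, and the phenoxide attacks the more substituted allyl terminus under kinetic control at low temperature, as known for the reverse prenylation of phenols.

Step 11
Reactants: 16 6-methoxy-2-{2-methoxy-4-[(triisopropylsilyl)oxy]phenyl}-4-[(2-methylbut-3-en-2-yl)oxy]benzofuran-3-carbaldehyde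
Product: 18 4-hydroxy-6-methoxy-2-{2-methoxy-4-[(triisopropylsilyl)oxy]phenyl}-5-(3-methylbut-2-en-1-yl)benzofuran-3-carbaldehyde, via C5-prenyl cyclohexadienone 17 (not isolated)
Conditions: PhMe, 110 °C, base-washed glassware
Reagents that add atoms: none
Why: Aromatic Claisen rearrangement ([3,3] shift, eased by the gem-dimethyl group and by relief of peri strain), in which C3a is blocked so the allyl terminus can bond only to C5, allyl inversion turns 1,1-dimethylallyl into prenyl, and enolisation of 17 erases its racemic C5 stereocentre and restores ring A.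

Step 12
Reactants: 18 4-hydroxy-6-methoxy-2-{2-methoxy-4-[(triisopropylsilyl)oxy]phenyl}-5-(3-methylbut-2-en-1-yl)benzofuran-3-carbaldehyde
Product: 19 4-hydroxy-2-(4-hydroxy-2-methoxyphenyl)-6-methoxy-5-(3-methylbut-2-en-1-yl)benzofuran-3-carbaldehyde (target)
Conditions: Bu4NF (1.1 equiv), AcOH (1.1 equiv), THF, 0 °C
Reagents that add atoms: none
Why: Fluoride cleavage of the aryl silyl ether, driven by the Si–F bond and buffered with AcOH so that the aldehyde and the acid-sensitive ortho-prenylphenol unit stay untouched.

**Compound list**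
1 | 1-bromo-3,5-dimethoxybenzene | COc1cc(Br)cc(OC)c1 | starting material
2 | 1-bromo-2-iodo-3,5-dimethoxybenzene | COc1cc(Br)c(I)c(OC)c1 | intermediate
3 | 1-(4-hydroxy-2-methoxyphenyl)ethanone | CC(=O)c1ccc(O)cc1OC | starting material
4 | 1-[4-(benzyloxy)-2-methoxyphenyl]ethanone | CC(=O)c1ccc(OCc2ccccc2)cc1OC | intermediate
5 | dimethyl carbonate | COC(=O)OC | starting material
6 | methyl 3-[4-(benzyloxy)-2-methoxyphenyl]-3-oxopropanoate | COC(=O)CC(=O)c1ccc(OCc2ccccc2)cc1OC | intermediate
7 | methyl 3-[4-(benzyloxy)-2-methoxyphenyl]-2-(2-bromo-4,6-dimethoxyphenyl)-3-oxopropanoate (racemic, not isolated) | COC(=O)C(C(=O)c1ccc(OCc2ccccc2)cc1OC)c1c(Br)cc(OC)cc1OC | intermediate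
8 | methyl 2-[4-(benzyloxy)-2-methoxyphenyl]-4,6-dimethoxybenzofuran-3-carboxylate | COC(=O)c1c(-c2ccc(OCc3ccccc3)cc2OC)oc2cc(OC)cc(OC)c12 | intermediate
9 | {2-[4-(benzyloxy)-2-methoxyphenyl]-4,6-dimethoxybenzofuran-3-yl}methanol | OCc1c(-c2ccc(OCc3ccccc3)cc2OC)oc2cc(OC)cc(OC)c12 | intermediate
10 | 2-[4-(benzyloxy)-2-methoxyphenyl]-4,6-dimethoxybenzofuran-3-carbaldehyde | O=Cc1c(-c2ccc(OCc3ccccc3)cc2OC)oc2cc(OC)cc(OC)c12 | intermediate
11 | 4-hydroxy-2-(4-hydroxy-2-methoxyphenyl)-6-methoxybenzofuran-3-carbaldehyde | O=Cc1c(-c2ccc(O)cc2OC)oc2cc(OC)cc(O)c12 | intermediate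
12 | 4-hydroxy-6-methoxy-2-{2-methoxy-4-[(triisopropylsilyl)oxy]phenyl}benzofuran-3-carbaldehyde | O=Cc1c(-c2ccc(O[Si](C(C)C)(C(C)C)C(C)C)cc2OC)oc2cc(OC)cc(O)c12 | intermediate
13 | 2-methylbut-3-en-2-ol | CC(C)(O)C=C | starting material
14 | lithium 2-methylbut-3-en-2-olate (not isolated) | [Li+].[O-]C(C)(C)C=C | intermediate
15 | tert-butyl 2-methylbut-3-en-2-yl carbonate | CC(C)(C)OC(=O)OC(C)(C)C=C | intermediate
16 | 6-methoxy-2-{2-methoxy-4-[(triisopropylsilyl)oxy]phenyl}-4-[(2-methylbut-3-en-2-yl)oxy]benzofuran-3-carbaldehyde | O=Cc1c(-c2ccc(O[Si](C(C)C)(C(C)C)C(C)C)cc2OC)oc2cc(OC)cc(OC(C)(C)C=C)c12 | intermediate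
17 | 6-methoxy-2-{2-methoxy-4-[(triisopropylsilyl)oxy]phenyl}-5-(3-methylbut-2-en-1-yl)-4-oxo-4,5-dihydrobenzofuran-3-carbaldehyde (racemic, not isolated) | O=Cc1c(-c2ccc(O[Si](C(C)C)(C(C)C)C(C)C)cc2OC)oc2C=C(OC)C(CC=C(C)C)C(=O)c12 | intermediate
18 | 4-hydroxy-6-methoxy-2-{2-methoxy-4-[(triisopropylsilyl)oxy]phenyl}-5-(3-methylbut-2-en-1-yl)benzofuran-3-carbaldehyde | O=Cc1c(-c2ccc(O[Si](C(C)C)(C(C)C)C(C)C)cc2OC)oc2cc(OC)c(CC=C(C)C)c(O)c12 | intermediate
19 | 4-hydroxy-2-(4-hydroxy-2-methoxyphenyl)-6-methoxy-5-(3-methylbut-2-en-1-yl)benzofuran-3-carbaldehyde | COc1cc(O)ccc1-c1oc2cc(OC)c(CC=C(C)C)c(O)c2c1C=O | target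

Total step count: 12
Longest linear sequence: 10 steps (3 → 4 → 6 → 8 → 9 → 10 → 11 → 12 → 16 → 18 → 19; steps 2–8 and 10–12)

**Steps most likely to fail**

1. Step 4.
   - What may go wrong: insertion of copper into the C–I bond, crowded on both sides by bromine and a methoxy group, may be slow. Proto-deiodination of 2 and retro-Claisen cleavage of the keto ester could then take over.
   - Fallback (sets out from 4, comes back at 10): the C3–C3a bond is made by a 1,2-aryl shift instead of a cross-coupling.
   - Commercial 2-hydroxy-4,6-dimethoxybenzaldehyde is protected (MOMCl, i-Pr2NEt, CH2Cl2) as 2,4-dimethoxy-6-(methoxymethoxy)benzaldehyde F1.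
   - Claisen–Schmidt condensation with ketone 4 (KOH, EtOH, rt) should give (E)-1-[4-(benzyloxy)-2-methoxyphenyl]-3-[2,4-dimethoxy-6-(methoxymethoxy)phenyl]prop-2-en-1-one F2.
   - PhI(OH)OTs in MeOH then brings about the known oxidative rearrangement of chalcones. The electron-rich ring A aryl group moves from the β- to the α-carbon, giving 1-[4-(benzyloxy)-2-methoxyphenyl]-2-[2,4-dimethoxy-6-(methoxymethoxy)phenyl]-3,3-dimethoxypropan-1-one F3.
   - p-TsOH in (CF3)2CHOH removes the MOM group, closes the freed phenol on the ketone, dehydrates and unmasks the acetal. This should deliver aldehyde 10 directly at the right oxidation level.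

2. Step 10.
   - What may go wrong: the chelated, peri-shielded phenoxide may attack only sluggishly. The kinetic tertiary ether may also drift to the linear prenyl ether through re-ionisation by palladium.
   - Fallback (sets out from 12, comes back at 16): the bulky π-allyl electrophile is replaced by a slim, linear copper-bound propargylic one, and the resulting ether cannot isomerise.
   - Compound 12 is treated with 3-chloro-3-methylbut-1-yne, CuCl2·2H2O (cat.) and DBU in MeCN at 0 °C. This should give 6-methoxy-2-{2-methoxy-4-[(triisopropylsilyl)oxy]phenyl}-4-[(2-methylbut-3-yn-2-yl)oxy]benzofuran-3-carbaldehyde F4.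
   - Semi-hydrogenation (H2, Pd/CaCO3 poisoned with Pb(OAc)2, quinoline, EtOAc) then leads to 16.

3. Step 7.
   - What may go wrong: the three methyl ethers may not be fully discriminated, or the benzyl group may transfer to the electron-rich ring A carbons.
   - Fallback (sets out from 10, comes back at 12): the two ether cleavages are uncoupled, so no benzyl cation is ever formed.
   - Hydrogenolysis of 10 (H2, Pd/C, EtOAc) should give 2-(4-hydroxy-2-methoxyphenyl)-4,6-dimethoxybenzofuran-3-carbaldehyde F5.
   - Silylation (i-Pr3SiCl, imidazole, DMF) gives 4,6-dimethoxy-2-{2-methoxy-4-[(triisopropylsilyl)oxy]phenyl}benzofuran-3-carbaldehyde F6.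
   - MgI2·OEt2 in toluene/THF at 60 °C then cuts only the methyl ether that can share a magnesium chelate with the formyl oxygen (SN2 by iodide), giving 12.

**Further compounds**
F1 | step 4 | 2,4-dimethoxy-6-(methoxymethoxy)benzaldehyde | COCOc1cc(OC)cc(OC)c1C=O
F2 | step 4 | (E)-1-[4-(benzyloxy)-2-methoxyphenyl]-3-[2,4-dimethoxy-6-(methoxymethoxy)phenyl]prop-2-en-1-one | COCOc1cc(OC)cc(OC)c1/C=C/C(=O)c1ccc(OCc2ccccc2)cc1OC
F3 | step 4 | 1-[4-(benzyloxy)-2-methoxyphenyl]-2-[2,4-dimethoxy-6-(methoxymethoxy)phenyl]-3,3-dimethoxypropan-1-one (racemic) | COCOc1cc(OC)cc(OC)c1C(C(OC)OC)C(=O)c1ccc(OCc2ccccc2)cc1OC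
F4 | step 10 | 6-methoxy-2-{2-methoxy-4-[(triisopropylsilyl)oxy]phenyl}-4-[(2-methylbut-3-yn-2-yl)oxy]benzofuran-3-carbaldehyde | O=Cc1c(-c2ccc(O[Si](C(C)C)(C(C)C)C(C)C)cc2OC)oc2cc(OC)cc(OC(C)(C)C#C)c12
F5 | step 7 | 2-(4-hydroxy-2-methoxyphenyl)-4,6-dimethoxybenzofuran-3-carbaldehyde | O=Cc1c(-c2ccc(O)cc2OC)oc2cc(OC)cc(OC)c12
F6 | step 7 | 4,6-dimethoxy-2-{2-methoxy-4-[(triisopropylsilyl)oxy]phenyl}benzofuran-3-carbaldehyde | O=Cc1c(-c2ccc(O[Si](C(C)C)(C(C)C)C(C)C)cc2OC)oc2cc(OC)cc(OC)c12
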